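## Retrosynthetic overview

1. The last bond is C2–Br, made by SEAr on a pentabromide whose axis is already fixed. Before it comes the new step, a catalytic atroposelective C2'-bromination that locks the N1–C3' axis by dynamic kinetic resolution of a tetrabromide.
2. The tetrabromide comes from a 3-(indolin-1-yl)indole by DDQ aromatisation, C3-bromination and N-deacetylation.
3. The N1–C3' bond comes from a metal-free enamine condensation of 1-acetyl-4,5-dibromoindolin-3-one with 5-bromoindoline.
4. The indolinone comes from a Heumann-type ring closure of an N-(carboxymethyl)anthranilic acid. That acid comes from para-bromination of 2-amino-6-bromobenzoic acid, which sets the 4',5'-dibromo pattern.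
5. Ring order: the pyrrole ring of unit B is built first. The five-membered ring of unit A is bought as an indoline and aromatised after the C–N bond is made.

Locants: unprimed means unit A (the N-linked indole). Primed means unit B (the C3'-linked indole).

Assumption: the SMILES has no stereodescriptor and the only stereogenic element is the hindered N1–C3' axis, so "single enantiomer" is taken as one atropisomer, drawn here as (aS) (dihedral C2–N1–C3'–C2' positive); SMILES cannot show the axis, so it is given in the names, and the mirror-image catalyst gives the antipode if the natural sample proves to be (aR).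

## Route

Step 1
Reactants: 1 2-amino-6-bromobenzoic acid
Product: 2 6-amino-2,3-dibromobenzoic acid
Conditions: NBS (1.0 equiv), DMF, 0 °C to 25 °C
Reagents that add atoms: N-bromosuccinimide (NBS), O=C1CCC(=O)N1Br
Why: Electrophilic aromatic substitution in which the free NH2 group directs para, giving the vicinal dibromide by the same selectivity that is used to make 5-bromo-4-chloroindoxyl precursors.

Step 2
Reactants: 2 6-amino-2,3-dibromobenzoic acid
Product: 3 2,3-dibromo-6-[(carboxymethyl)amino]benzoic acid
Conditions: ClCH2CO2H (1.2 equiv), Na2CO3 (2 equiv), H2O, reflux, 6 h; then aq HCl to pH 2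
Reagents that add atoms: chloroacetic acid, OC(=O)CCl
Why: SN2 N-alkylation of the aniline by chloroacetate (first stage of the Heumann indoxyl synthesis), which stops at mono-alkylation because the product nitrogen is deactivated and flanked by the carboxylate.

Step 3
Reactants: 3 2,3-dibromo-6-[(carboxymethyl)amino]benzoic acid
Product: 4 1-acetyl-4,5-dibromo-1H-indol-3-yl acetate
Conditions: Ac2O, NaOAc, 140 °C, 1 h
Reagents that add atoms: acetic anhydride, CC(=O)OC(C)=O
Why: Heumann–Rössing indoxyl synthesis, in which Ac2O/NaOAc closes the glycine CH2 onto the activated aryl carboxyl group with loss of CO2 and acetylates N and O in the same operation, building the pyrrole ring of unit B without touching either C–Br bond.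

Step 4
Reactants: 4 1-acetyl-4,5-dibromo-1H-indol-3-yl acetate
Product: 5 1-acetyl-4,5-dibromo-1,2-dihydro-3H-indol-3-one
Conditions: Na2SO3 (2 equiv), H2O/EtOH 1:1, 80 °C, N2, 1 h
Reagents that add atoms: none
Why: Chemoselective hydrolysis of the enol ester, which is far more labile than the N-acetyl group, followed by tautomerisation to the ketone, while the retained N-acetyl group blocks indigo-type oxidative dimerisation.

Step 5
Reactants: 5 1-acetyl-4,5-dibromo-1,2-dihydro-3H-indol-3-one; 6 5-bromoindoline
Product: 7 1'-acetyl-4',5,5'-tribromo-2,3-dihydro-1'H-1,3'-biindole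
Conditions: p-TsOH·H2O (10 mol %), PhMe, Dean–Stark, 115 °C, N2, 16 h
Reagents that add atoms: none
Why: Acid-catalysed enamine condensation of a ketone with a secondary amine, known for N-acetylindoxyl with anilines and cyclic amines, driven by water removal and by the enamine being an aromatic indole, and metal-free so that all three C–Br bonds survive.

Step 6
Reactants: 7 1'-acetyl-4',5,5'-tribromo-2,3-dihydro-1'H-1,3'-biindole
Product: 8 1'-acetyl-4',5,5'-tribromo-1'H-1,3'-biindole
Conditions: DDQ (1.1 equiv), PhMe, 25 °C, 2 h
Reagents that add atoms: none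
Why: DDQ dehydrogenation of an N-aryl indoline (hydride abstraction next to N, then proton loss) aromatises unit A, and the N-acetylated, dibrominated unit B is too electron-poor to be oxidised.

Step 7
Reactants: 8 1'-acetyl-4',5,5'-tribromo-1'H-1,3'-biindole
Product: 9 1'-acetyl-3,4',5,5'-tetrabromo-1'H-1,3'-biindole
Conditions: NBS (1.0 equiv), DMF, −20 °C to 0 °C, dark
Reagents that add atoms: N-bromosuccinimide (NBS), O=C1CCC(=O)N1Br
Why: SEAr at the free C3 of unit A, by far the most nucleophilic carbon, while unit B is switched off by its N-acetyl group and two bromines.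

Step 8
Reactants: 9 1'-acetyl-3,4',5,5'-tetrabromo-1'H-1,3'-biindole
Product: 10 3,4',5,5'-tetrabromo-1'H-1,3'-biindole (racemic, axis still turning)
Conditions: K2CO3 (20 mol %), MeOH/THF 1:1, 0 °C to 25 °C
Reagents that add atoms: none
Why: Base-catalysed methanolysis of an N-acylindole, an activated amide with an indolide leaving group, frees N1'–H as the handle for the catalyst of the next step and leaves the aryl and C3 bromides alone.

Step 9
Reactants: 10 3,4',5,5'-tetrabromo-1'H-1,3'-biindole
Product: 11 (aR)-2',3,4',5,5'-pentabromo-1'H-1,3'-biindole (dihedral C2–N1–C3'–C2' positive)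
Conditions: TRIP [3,3'-bis(2,4,6-triisopropylphenyl)-1,1'-binaphthyl-2,2'-diyl hydrogen phosphate] (10 mol %, the one enantiomer that gives the required axial configuration), NBS (1.05 equiv in 10 portions over 20 h), PhMe/CH2Cl2 4:1, 4 Å sieves, 30 °C, dark
Reagents that add atoms: N-bromosuccinimide (NBS), O=C1CCC(=O)N1Br
Why: Proposed new method: a chiral-phosphoric-acid-catalysed atroposelective C2'-bromination run as a dynamic kinetic resolution of a C–N axis between two five-membered rings, in which the axis of 10 still turns at 30 °C (planar passage needs only C2–H past C4'–Br and C7–H past C2'–H, estimated at roughly 20–24 kcal/mol), the catalyst binds N1'–H through P=O and NBS through P–OH and so delivers Br+ to one face of the C2'=C3' bond, that face is open only in the rotamer that turns its small C2–H edge rather than its C7–H benzo edge toward it, and after proton loss the new in-plane C2'–Br forces C7–H to pass a bromine on either side, which raises the barrier above about 30 kcal/mol and freezes that rotamer; C2' should outrun C2 because unit B is activated by the hydrogen-bonded phosphate whereas C2 lies next to C3–Br on a ring without an N–H handle; the closest known reaction types are peptide- or phosphoric-acid-catalysed atroposelective brominations of biaryls and 3-arylquinazolinones and phosphate-controlled face-selective bromination of tryptamine C2=C3 bonds, none of which has been shown on a 1,3'-biindole.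

Step 10
Reactants: 11 (aR)-2',3,4',5,5'-pentabromo-1'H-1,3'-biindole
Product: 12 (aS)-2,2',3,4',5,5'-hexabromo-1'H-1,3'-biindole (rivularin A)
Conditions: NBS (1.1 equiv), DMF, 0 °C to 20 °C, dark
Reagents that add atoms: N-bromosuccinimide (NBS), O=C1CCC(=O)N1Br
Why: SEAr of a 1-substituted 3-bromoindole to the 2,3-dibromoindole (direct C2 attack or C3 ipso attack with 1,2-shift), the only activated position left, run far below the temperature at which the axis could turn, so the spatial arrangement is kept and the descriptor changes from aR to aS only because C2 now outranks C7a.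

## Compound list

1 | 2-amino-6-bromobenzoic acid | Nc1cccc(Br)c1C(=O)O | starting material
2 | 6-amino-2,3-dibromobenzoic acid | Nc1ccc(Br)c(Br)c1C(=O)O | intermediate
3 | 2,3-dibromo-6-[(carboxymethyl)amino]benzoic acid | OC(=O)CNc1ccc(Br)c(Br)c1C(=O)O | intermediate
4 | 1-acetyl-4,5-dibromo-1H-indol-3-yl acetate | CC(=O)Oc1cn(C(C)=O)c2ccc(Br)c(Br)c12 | intermediate
5 | 1-acetyl-4,5-dibromo-1,2-dihydro-3H-indol-3-one | CC(=O)N1CC(=O)c2c1ccc(Br)c2Br | intermediate
6 | 5-bromoindoline (5-bromo-2,3-dihydro-1H-indole) | Brc1ccc2NCCc2c1 | starting material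
7 | 1'-acetyl-4',5,5'-tribromo-2,3-dihydro-1'H-1,3'-biindole | CC(=O)n1cc(N2CCc3cc(Br)ccc23)c2c(Br)c(Br)ccc12 | intermediate
8 | 1'-acetyl-4',5,5'-tribromo-1'H-1,3'-biindole | CC(=O)n1cc(-n2ccc3cc(Br)ccc23)c2c(Br)c(Br)ccc12 | intermediate
9 | 1'-acetyl-3,4',5,5'-tetrabromo-1'H-1,3'-biindole | CC(=O)n1cc(-n2cc(Br)c3cc(Br)ccc23)c2c(Br)c(Br)ccc12 | intermediate
10 | 3,4',5,5'-tetrabromo-1'H-1,3'-biindole (racemic, axis labile) | Brc1cn(-c2c[nH]c3ccc(Br)c(Br)c23)c2ccc(Br)cc12 | intermediate
11 | (aR)-2',3,4',5,5'-pentabromo-1'H-1,3'-biindole | Brc1cn(-c2c(Br)[nH]c3ccc(Br)c(Br)c23)c2ccc(Br)cc12 | intermediate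
12 | (aS)-2,2',3,4',5,5'-hexabromo-1'H-1,3'-biindole, rivularin A | Brc1ccc2c(c1)c(Br)c(Br)n2-c1c(Br)[nH]c2ccc(Br)c(Br)c12 | target

## Step count

- Total step count: 10.
- Longest linear sequence: 10 steps (1 to 12). Compound 6 is bought.

## The three steps most likely to fail

**Risk 1 – step 9 (the proposed new step).**
- The axis of 10 may turn too slowly at 30 °C. The reaction would then be only a kinetic resolution, so the barrier should be measured first by dynamic HPLC on a chiral phase.
- Uncatalysed bromination, or bromination at C2 before C2', would also lock the axis and lower the ee.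
- The sense of induction cannot be predicted. It is assigned by anomalous-dispersion crystallography on 11 or 12.
- The fallback is known chemistry, a classical resolution through covalent diastereomers. It sets out from 10 and comes back to the route at 12.
- NBS (2.1 equiv) in DMF at 0 °C to 20 °C turns 10 into racemic 2,2',3,4',5,5'-hexabromo-1'H-1,3'-biindole F1.
- NaH and (1R,2S,5R)-(−)-menthyl chloroformate in THF at 0 °C acylate N1' and give two carbamates that differ only at the axis. These are (1R,2S,5R)-menthyl (aS)-2,4,5-tribromo-3-(2,3,5-tribromo-1H-indol-1-yl)-1H-indole-1-carboxylate F2 and (1R,2S,5R)-menthyl (aR)-2,4,5-tribromo-3-(2,3,5-tribromo-1H-indol-1-yl)-1H-indole-1-carboxylate F3.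
- The two carbamates are separated by chromatography and crystallisation. K2CO3 (catalytic) in MeOH/THF at 0 °C then cleaves the carbamate of F2 to give 12.

**Risk 2 – step 5.**
- The ketone of 5 is crowded by the peri C4–Br and 5-bromoindoline is a weak, secondary nucleophile. Condensation may stall, or acetyl transfer to the amine may compete.
- The fallback forms the C–N bond with a less hindered primary aniline and closes the indoline ring afterwards. It sets out from 5 and comes back at 7.
- Commercial 2-(2-aminophenyl)ethanol (Nc1ccccc1CCO) is brominated para to nitrogen with NBS in DMF to give 2-(2-amino-5-bromophenyl)ethanol F4.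
- F4 condenses with 5 under catalytic p-TsOH in toluene (the known aniline/N-acetylindoxyl condensation) to give 1-acetyl-4,5-dibromo-3-{[4-bromo-2-(2-hydroxyethyl)phenyl]amino}-1H-indole F5.
- MsCl/Et3N in CH2Cl2 at 0 °C gives 2-{2-[(1-acetyl-4,5-dibromo-1H-indol-3-yl)amino]-5-bromophenyl}ethyl methanesulfonate F6.
- Cs2CO3 in DMF at 50 °C closes the five-membered ring by intramolecular N-alkylation to give 7.

**Risk 3 – step 10.**
- C2 lies between C3–Br and the perpendicular unit B, whose C2'–Br and C4'–Br shield both faces. SEAr may be slow, or it may drift to C6 or to N1'.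
- The fallback inverts the polarity at C2 by deprotonative metalation followed by an electrophilic bromine quench. It sets out from 11 and comes back at 12.
- Boc2O with catalytic DMAP in CH2Cl2 gives tert-butyl (aR)-2,4,5-tribromo-3-(3,5-dibromo-1H-indol-1-yl)-1H-indole-1-carboxylate F7.
- TMPMgCl·LiCl (1.2 equiv) in THF at −30 °C removes the most acidic proton, C2–H between N1 and C3–Br, without halogen–metal exchange. This gives tert-butyl (aS)-2,4,5-tribromo-3-[3,5-dibromo-2-(chloromagnesio)-1H-indol-1-yl]-1H-indole-1-carboxylate F8, which is not isolated.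
- 1,2-Dibromo-1,1,2,2-tetrachloroethane converts it into tert-butyl (aS)-2,4,5-tribromo-3-(2,3,5-tribromo-1H-indol-1-yl)-1H-indole-1-carboxylate F9.
- TFA in CH2Cl2 at 0 °C removes the Boc group to give 12.

## Further compounds

F1 | step 9 | racemic 2,2',3,4',5,5'-hexabromo-1'H-1,3'-biindole | Brc1ccc2c(c1)c(Br)c(Br)n2-c1c(Br)[nH]c2ccc(Br)c(Br)c12
F2 | step 9 | (1R,2S,5R)-menthyl (aS)-2,4,5-tribromo-3-(2,3,5-tribromo-1H-indol-1-yl)-1H-indole-1-carboxylate | CC(C)[C@@H]1CC[C@@H](C)C[C@H]1OC(=O)n1c(Br)c(-n2c(Br)c(Br)c3cc(Br)ccc23)c2c(Br)c(Br)ccc12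
F3 | step 9 | (1R,2S,5R)-menthyl (aR)-2,4,5-tribromo-3-(2,3,5-tribromo-1H-indol-1-yl)-1H-indole-1-carboxylate | CC(C)[C@@H]1CC[C@@H](C)C[C@H]1OC(=O)n1c(Br)c(-n2c(Br)c(Br)c3cc(Br)ccc23)c2c(Br)c(Br)ccc12
F4 | step 5 | 2-(2-amino-5-bromophenyl)ethanol | Nc1ccc(Br)cc1CCO
F5 | step 5 | 1-acetyl-4,5-dibromo-3-{[4-bromo-2-(2-hydroxyethyl)phenyl]amino}-1H-indole | CC(=O)n1cc(Nc2ccc(Br)cc2CCO)c2c(Br)c(Br)ccc12
F6 | step 5 | 2-{2-[(1-acetyl-4,5-dibromo-1H-indol-3-yl)amino]-5-bromophenyl}ethyl methanesulfonate | CC(=O)n1cc(Nc2ccc(Br)cc2CCOS(C)(=O)=O)c2c(Br)c(Br)ccc12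
F7 | step 10 | tert-butyl (aR)-2,4,5-tribromo-3-(3,5-dibromo-1H-indol-1-yl)-1H-indole-1-carboxylate | CC(C)(C)OC(=O)n1c(Br)c(-n2cc(Br)c3cc(Br)ccc23)c2c(Br)c(Br)ccc12
F8 | step 10 | tert-butyl (aS)-2,4,5-tribromo-3-[3,5-dibromo-2-(chloromagnesio)-1H-indol-1-yl]-1H-indole-1-carboxylate | CC(C)(C)OC(=O)n1c(Br)c(-n2c([Mg]Cl)c(Br)c3cc(Br)ccc23)c2c(Br)c(Br)ccc12
F9 | step 10 | tert-butyl (aS)-2,4,5-tribromo-3-(2,3,5-tribromo-1H-indol-1-yl)-1H-indole-1-carboxylate | CC(C)(C)OC(=O)n1c(Br)c(-n2c(Br)c(Br)c3cc(Br)ccc23)c2c(Br)c(Br)ccc12
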